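**Retrosynthetic overview**

1. Target 22 is (2R,4S)-2-(ring A)-4-(ring B)pentan-3-one, where ring A is the 3,5-dimethyl-6-pentyl-γ-pyrone and ring B the 6-ethyl-3,5-dimethyl-γ-pyrone; chain C2 sits on ring A, C3 is the ketone, chain C4 sits on C2 of ring B. The last disconnection is the chain C3–C4 bond, made by a nickel-catalysed enantioconvergent reductive acyl cross-coupling of (R)-acid chloride 17 with racemic secondary chloride 21.
2. Enabling feature: chain C4 is the lateral carbon on C2 of ring B, so a radical there is planar and delocalised over C2=C3 and the C4 carbonyl of ring B. A racemic chloride therefore suffices, the chiral catalyst alone sets chain C4, and the base-free medium spares both epimerisable centres flanking the ketone.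
3. Ring B comes from a one-pot double C-acylation of pentan-3-one by the two propanoyl groups of propanoic anhydride with cyclodehydration, giving the symmetrical pyranone 19 (two ring C–C bonds, then closure at oxygen); chlorination of one of its two equivalent ethyl groups gives 21.
4. Ring A is made from another heteroaromatic ring: isoxazole 7 (nitrile oxide–enamine cycloaddition) is acylated at its 5-ethyl group by the Roche-ester Weinreb amide 10 (chiral-pool source of chain C2). N–O hydrogenolysis and acid then turn the isoxazole into γ-pyrone ring A (closure at oxygen), and the side-chain CH2OH is raised to the acid chloride.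
5. Order of ring formation: isoxazole (step 2), ring A (step 6), ring B (step 10); the two pyranones are joined last (step 12).

Key step: step 12

Remark: hexanal oxime is taken as a purchasable starting material, and the antipode of the bis(oxazoline) ligand that gives the S centre at chain C4 is to be fixed on a model coupling of 21 with a simple acid chloride.

**Route**

Step 1
Reactants: 1 pentan-3-one
Product: 2 1-(pent-2-en-3-yl)pyrrolidine (E/Z mixture)
Conditions: pyrrolidine, p-TsOH·H2O (cat.), toluene, reflux, Dean–Stark
Reagents that add atoms: pyrrolidine, C1CCNC1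
Why: Acid-catalysed enamine formation with azeotropic removal of water should give a single constitutional enamine because the ketone is symmetrical, and its E/Z geometry is irrelevant since the sp3 centres of the later cycloadduct disappear on aromatisation.

Step 2
Reactants: 2 1-(pent-2-en-3-yl)pyrrolidine; 3 hexanal oxime
Product: 7 5-ethyl-4-methyl-3-pentylisoxazole, via hydroximoyl chloride 4 (not isolated), via nitrile oxide 5 (not isolated), via aminoisoxazoline 6 (not isolated)
Conditions: N-chlorosuccinimide, pyridine (cat.), CHCl3, rt; then 2, Et3N (slow addition), 0 °C to rt; then 2 M aq. HCl, rt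
Reagents that add atoms: none
Why: Chlorination of the aldoxime and dehydrochlorination should give the nitrile oxide, whose Huisgen 1,3-dipolar cycloaddition to the electron-rich enamine is regiospecific (oxygen to the amine-bearing carbon), and acid-promoted loss of pyrrolidine aromatises the adduct to the regiodefined isoxazole.

Step 3
Reactants: 8 methyl (S)-3-hydroxy-2-methylpropanoate
Product: 9 methyl (S)-3-[(tert-butyldiphenylsilyl)oxy]-2-methylpropanoate
Conditions: t-BuPh2SiCl, imidazole, CH2Cl2, 0 °C to rt
Reagents that add atoms: tert-butyl(chloro)diphenylsilane, CC(C)(C)[Si](Cl)(c1ccccc1)c1ccccc1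
Why: Imidazole-mediated silylation of the primary alcohol should install an acid-stable silyl ether without touching the chiral-pool stereocentre.

Step 4
Reactants: 9 methyl (S)-3-[(tert-butyldiphenylsilyl)oxy]-2-methylpropanoate
Product: 10 (S)-3-[(tert-butyldiphenylsilyl)oxy]-N-methoxy-N,2-dimethylpropanamide
Conditions: MeNH(OMe)·HCl, i-PrMgCl, THF, −20 °C to 0 °C
Reagents that add atoms: N,O-dimethylhydroxylamine hydrochloride, CNOC.Cl
Why: Direct aminolysis of the ester by the magnesium amide of N,O-dimethylhydroxylamine (Weinreb amide formation) is fast at low temperature and should leave the α-stereocentre intact.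

Step 5
Reactants: 7 5-ethyl-4-methyl-3-pentylisoxazole; 10 (S)-3-[(tert-butyldiphenylsilyl)oxy]-N-methoxy-N,2-dimethylpropanamide
Product: 12 (4S)-5-[(tert-butyldiphenylsilyl)oxy]-4-methyl-2-(4-methyl-3-pentylisoxazol-5-yl)pentan-3-one (both C2 epimers), via lithiated isoxazole 11 (not isolated)
Conditions: LiN(iPr)2, THF, −78 °C; then 10, −78 °C to −40 °C; aq. NH4Cl
Reagents that add atoms: none
Why: Lateral lithiation should occur selectively at the 5-alkyl group of the isoxazole, and acylation by the Weinreb amide (Weinreb ketone synthesis) stops at the chelated tetrahedral adduct, so the Roche centre is not enolised and the new, uncontrolled centre is of no consequence because it becomes an sp2 ring carbon in step 6.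

Step 6
Reactants: 12 (4S)-5-[(tert-butyldiphenylsilyl)oxy]-4-methyl-2-(4-methyl-3-pentylisoxazol-5-yl)pentan-3-one
Product: 14 2-[(2S)-1-[(tert-butyldiphenylsilyl)oxy]propan-2-yl]-3,5-dimethyl-6-pentyl-4H-pyran-4-one, via enaminone 13 (not isolated)
Conditions: H2 (1 atm), Raney Ni, EtOH, rt; then CF3CO2H, CH2Cl2, 0 °C to rt
Reagents that add atoms: none
Why: Hydrogenolysis of the weak N–O bond should unmask the β-diketone as its vinylogous amide, and under acid the enol oxygen of the side-chain ketone attacks the protonated amino-bearing carbon with loss of ammonia (isoxazole-to-γ-pyrone ring transformation, closure at oxygen), enolisation running towards the doubly activated CH and not towards the Roche-derived centre.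

Step 7
Reactants: 14 2-[(2S)-1-[(tert-butyldiphenylsilyl)oxy]propan-2-yl]-3,5-dimethyl-6-pentyl-4H-pyran-4-one
Product: 15 2-[(2S)-1-hydroxypropan-2-yl]-3,5-dimethyl-6-pentyl-4H-pyran-4-one
Conditions: HF·pyridine, pyridine, THF, 0 °C to rt
Reagents that add atoms: none
Why: Buffered fluoride desilylation should free the primary alcohol under conditions too weakly basic to deprotonate the lateral stereocentre.

Step 8
Reactants: 15 2-[(2S)-1-hydroxypropan-2-yl]-3,5-dimethyl-6-pentyl-4H-pyran-4-one
Product: 16 (R)-2-(3,5-dimethyl-4-oxo-6-pentyl-4H-pyran-2-yl)propanoic acid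
Conditions: TEMPO (cat.), PhI(OAc)2, MeCN/H2O, 0 °C to rt
Reagents that add atoms: water, O
Why: Oxoammonium-mediated oxidation takes the primary alcohol through the aldehyde hydrate to the acid in a near-neutral medium, so the transient α-branched aldehyde should not epimerise (the descriptor changes from S to R only by priority).

Step 9
Reactants: 16 (R)-2-(3,5-dimethyl-4-oxo-6-pentyl-4H-pyran-2-yl)propanoic acid
Product: 17 (R)-2-(3,5-dimethyl-4-oxo-6-pentyl-4H-pyran-2-yl)propanoyl chloride
Conditions: 1-chloro-N,N,2-trimethylprop-1-en-1-amine, CH2Cl2, 0 °C; concentrate, use crude at once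
Reagents that add atoms: 1-chloro-N,N,2-trimethylprop-1-en-1-amine (Ghosez's reagent), CC(C)=C(Cl)N(C)C
Why: Acid chloride formation with the neutral α-chloroenamine avoids both a base, which would open the ketene pathway to racemisation, and oxalyl chloride, which would attack the nucleophilic pyranone carbonyl oxygen.

Step 10
Reactants: 1 pentan-3-one; 18 propanoic anhydride
Product: 19 2,6-diethyl-3,5-dimethyl-4H-pyran-4-one
Conditions: polyphosphoric acid, 95 °C
Reagents that add atoms: none
Why: In polyphosphoric acid the ketone should be C-acylated at both α-carbons by the two propanoyl groups of the one anhydride (the propanoic acid released in the first acylation is re-activated by the medium) and the resulting 1,3,5-triketone cyclodehydrated with closure at oxygen (acid-mediated γ-pyrone synthesis from a ketone and an acid anhydride), so that one ketone and one anhydride give the symmetrical ring B precursor and water only.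

Step 11
Reactants: 19 2,6-diethyl-3,5-dimethyl-4H-pyran-4-one
Product: 21 2-(1-chloroethyl)-6-ethyl-3,5-dimethyl-4H-pyran-4-one (racemic), via lithium dienolate 20 (not isolated)
Conditions: LiN(SiMe3)2, THF, −78 °C; then cannulate into Cl3CCCl3, THF, −78 °C
Reagents that add atoms: hexachloroethane, ClC(Cl)(Cl)C(Cl)(Cl)Cl
Why: Lateral deprotonation of one of the two equivalent ethyl groups gives the vinylogous enolate, which should be chlorinated at the exocyclic carbon because that restores the pyranone, and the new centre is left racemic on purpose since step 12 is stereoconvergent.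

Step 12
Reactants: 17 (R)-2-(3,5-dimethyl-4-oxo-6-pentyl-4H-pyran-2-yl)propanoyl chloride; 21 2-(1-chloroethyl)-6-ethyl-3,5-dimethyl-4H-pyran-4-one
Product: 22 (2R,4S)-2-(3,5-dimethyl-4-oxo-6-pentyl-4H-pyran-2-yl)-4-(6-ethyl-3,5-dimethyl-4-oxo-4H-pyran-2-yl)pentan-3-one
Conditions: NiCl2·dme (10 mol %), chiral 4,5-diphenyl-bis(oxazoline) ligand, Mn powder, 2,6-dimethylbenzoic acid, 3 Å MS, DMA/THF, 20 °C
Reagents that add atoms: none
Why: Zerovalent nickel carrying the chiral bis(oxazoline) should add oxidatively to the C(O)–Cl bond of 17, while a low-valent nickel species (turned over by Mn) abstracts chlorine from 21 to give the secondary radical on the carbon attached to C2 of ring B, planar and delocalised over C2=C3 and the C4 carbonyl of that ring; capture of this radical by the acylnickel complex and reductive elimination from trivalent nickel should form the chain C3–C4 bond. The closest known reaction type is the nickel-catalysed asymmetric reductive cross-coupling of acid chlorides with racemic secondary benzylic chlorides, which gives α-aryl-α-methyl ketones without base. No ring is closed, both γ-pyrones entering intact. The new chain C4 stereocentre is controlled by the chiral ligand on nickel at the radical-capture and reductive-elimination stage, so both enantiomers of 21 should converge on S, whereas the R centre at chain C2 is carried in from 17. The step needs cross- rather than homo-coupling, secured by the two different activation modes of the partners (two-electron oxidative addition for the acyl chloride, halogen-atom abstraction for the vinylogous α-keto C–Cl bond of 21), and it needs both epimerisable α-centres of 22 to survive, which the base-free medium at 20 °C should allow.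

**Compound list**

1 | pentan-3-one | CCC(=O)CC | starting material
2 | 1-(pent-2-en-3-yl)pyrrolidine (E/Z mixture) | CC=C(CC)N1CCCC1 | intermediate
3 | hexanal oxime | CCCCCC=NO | starting material
4 | N-hydroxyhexanimidoyl chloride | CCCCCC(Cl)=NO | intermediate
5 | hexanenitrile oxide | CCCCCC#[N+][O-] | intermediate
6 | 5-ethyl-4-methyl-3-pentyl-5-(pyrrolidin-1-yl)-4,5-dihydroisoxazole | CCCCCC1=NOC(CC)(N2CCCC2)C1C | intermediate
7 | 5-ethyl-4-methyl-3-pentylisoxazole | CCCCCc1noc(CC)c1C | intermediate
8 | methyl (S)-3-hydroxy-2-methylpropanoate | COC(=O)[C@@H](C)CO | starting material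
9 | methyl (S)-3-[(tert-butyldiphenylsilyl)oxy]-2-methylpropanoate | COC(=O)[C@@H](C)CO[Si](c1ccccc1)(c1ccccc1)C(C)(C)C | intermediate
10 | (S)-3-[(tert-butyldiphenylsilyl)oxy]-N-methoxy-N,2-dimethylpropanamide | CON(C)C(=O)[C@@H](C)CO[Si](c1ccccc1)(c1ccccc1)C(C)(C)C | intermediate
11 | 5-(1-lithioethyl)-4-methyl-3-pentylisoxazole | CCCCCc1noc(C(C)[Li])c1C | intermediate
12 | (4S)-5-[(tert-butyldiphenylsilyl)oxy]-4-methyl-2-(4-methyl-3-pentylisoxazol-5-yl)pentan-3-one (both C2 epimers) | CCCCCc1noc(C(C)C(=O)[C@@H](C)CO[Si](c2ccccc2)(c2ccccc2)C(C)(C)C)c1C | intermediate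
13 | (2S)-7-amino-1-[(tert-butyldiphenylsilyl)oxy]-2,4,6-trimethyldodec-6-ene-3,5-dione | CCCCCC(N)=C(C)C(=O)C(C)C(=O)[C@@H](C)CO[Si](c1ccccc1)(c1ccccc1)C(C)(C)C | intermediate
14 | 2-[(2S)-1-[(tert-butyldiphenylsilyl)oxy]propan-2-yl]-3,5-dimethyl-6-pentyl-4H-pyran-4-one | CCCCCc1oc([C@@H](C)CO[Si](c2ccccc2)(c2ccccc2)C(C)(C)C)c(C)c(=O)c1C | intermediate
15 | 2-[(2S)-1-hydroxypropan-2-yl]-3,5-dimethyl-6-pentyl-4H-pyran-4-one | CCCCCc1oc([C@@H](C)CO)c(C)c(=O)c1C | intermediate
16 | (R)-2-(3,5-dimethyl-4-oxo-6-pentyl-4H-pyran-2-yl)propanoic acid | CCCCCc1oc([C@@H](C)C(=O)O)c(C)c(=O)c1C | intermediate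
17 | (R)-2-(3,5-dimethyl-4-oxo-6-pentyl-4H-pyran-2-yl)propanoyl chloride | CCCCCc1oc([C@@H](C)C(=O)Cl)c(C)c(=O)c1C | intermediate
18 | propanoic anhydride | CCC(=O)OC(=O)CC | starting material
19 | 2,6-diethyl-3,5-dimethyl-4H-pyran-4-one | CCc1oc(CC)c(C)c(=O)c1C | intermediate
20 | lithium 2-ethyl-6-ethylidene-3,5-dimethyl-6H-pyran-4-olate | CC=C1OC(CC)=C(C)C(O[Li])=C1C | intermediate
21 | 2-(1-chloroethyl)-6-ethyl-3,5-dimethyl-4H-pyran-4-one (racemic) | CCc1oc(C(C)Cl)c(C)c(=O)c1C | intermediate
22 | (2R,4S)-2-(3,5-dimethyl-4-oxo-6-pentyl-4H-pyran-2-yl)-4-(6-ethyl-3,5-dimethyl-4-oxo-4H-pyran-2-yl)pentan-3-one | CCCCCc1oc([C@@H](C)C(=O)[C@@H](C)c2oc(CC)c(C)c(=O)c2C)c(C)c(=O)c1C | target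

**Step count and risks**

Total step count: 12. Longest linear sequence: 8 steps (steps 1, 2, 5, 6, 7, 8, 9, 12; the branch from the Roche ester through steps 3, 4, 5, 6, 7, 8, 9, 12 is equally long).

Steps most likely to fail:

1. Step 12. What may go wrong: loss of configuration at chain C2 through reversible ketene formation from the acid chloride or decarbonylation at the acylnickel stage, poor facial control at chain C4 (ligand–substrate mismatch, crowding by the C3 methyl of ring B next to the radical carbon), and reductive homo-coupling of 21. Fallback: the same bond is closed at the alcohol oxidation level by an anionic lateral aldol reaction. It sets out from alcohol 15 and pyranone 19. Dess–Martin oxidation of 15 (NaHCO3, CH2Cl2, 0 °C) should give (R)-2-(3,5-dimethyl-4-oxo-6-pentyl-4H-pyran-2-yl)propanal F1, which is added at −78 °C to lithium dienolate 20 (from 19 and LiN(SiMe3)2 in THF) to give 2-(3,5-dimethyl-4-oxo-6-pentyl-4H-pyran-2-yl)-4-(6-ethyl-3,5-dimethyl-4-oxo-4H-pyran-2-yl)pentan-3-ol F2 as a mixture of isomers. Facial control at chain C4 then rests on substrate bias, so the isomers having the arrangement of 22 at both methyl-bearing carbons are separated by chromatography and oxidised with Dess–Martin periodinane, which comes back to the route at 22.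

2. Step 6. What may go wrong: closure of the enaminone through nitrogen onto the side-chain ketone (4-pyridone formation) in competition with closure through oxygen, acid-induced epimerisation of the centre next to the ketone, and over-reduction of the ketone. Fallback: a nitrogen-free construction of ring A that sets out from Weinreb amide 10. EtMgBr (THF, 0 °C) should give (S)-1-[(tert-butyldiphenylsilyl)oxy]-2-methylpentan-3-one F3. Its kinetic lithium enolate (LiN(iPr)2, −78 °C) is added to propanal to give (2S)-1-[(tert-butyldiphenylsilyl)oxy]-5-hydroxy-2,4-dimethylheptan-3-one F4, and Dess–Martin oxidation gives the β-diketone (2S)-1-[(tert-butyldiphenylsilyl)oxy]-2,4-dimethylheptane-3,5-dione F5. Its dianion (excess LiN(iPr)2) is acylated at the terminal CH2 by methyl hexanoate (Claisen condensation) to give (2S)-1-[(tert-butyldiphenylsilyl)oxy]-2,4,6-trimethyldodecane-3,5,7-trione F6. Neutral cyclodehydration of this triketone (PPh3, CCl4, THF) comes back to the route at 14.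

3. Step 11. What may go wrong: proton transfer between the product and unreacted dienolate leading to double chlorination, alkylation of the dienolate by the product chloride, and elimination of HCl on work-up or on silica. Fallback: the chlorine is introduced in two steps through the alcohol, setting out from 19. Dienolate 20 is hydroxylated with Davis oxaziridine (2-(phenylsulfonyl)-3-phenyloxaziridine, THF, −78 °C) to give 2-ethyl-6-(1-hydroxyethyl)-3,5-dimethyl-4H-pyran-4-one F7, and treatment with SOCl2 (CH2Cl2, 0 °C) comes back to the route at 21.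

**Further compounds**

F1 | step 12 | (R)-2-(3,5-dimethyl-4-oxo-6-pentyl-4H-pyran-2-yl)propanal | CCCCCc1oc([C@@H](C)C=O)c(C)c(=O)c1C
F2 | step 12 | 2-(3,5-dimethyl-4-oxo-6-pentyl-4H-pyran-2-yl)-4-(6-ethyl-3,5-dimethyl-4-oxo-4H-pyran-2-yl)pentan-3-ol having the C2 and C4 arrangement of 22 (either C3 epimer) | CCCCCc1oc([C@@H](C)C(O)[C@@H](C)c2oc(CC)c(C)c(=O)c2C)c(C)c(=O)c1C
F3 | step 6 | (S)-1-[(tert-butyldiphenylsilyl)oxy]-2-methylpentan-3-one | CCC(=O)[C@@H](C)CO[Si](c1ccccc1)(c1ccccc1)C(C)(C)C
F4 | step 6 | (2S)-1-[(tert-butyldiphenylsilyl)oxy]-5-hydroxy-2,4-dimethylheptan-3-one (diastereomer mixture) | CCC(O)C(C)C(=O)[C@@H](C)CO[Si](c1ccccc1)(c1ccccc1)C(C)(C)C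
F5 | step 6 | (2S)-1-[(tert-butyldiphenylsilyl)oxy]-2,4-dimethylheptane-3,5-dione | CCC(=O)C(C)C(=O)[C@@H](C)CO[Si](c1ccccc1)(c1ccccc1)C(C)(C)C
F6 | step 6 | (2S)-1-[(tert-butyldiphenylsilyl)oxy]-2,4,6-trimethyldodecane-3,5,7-trione | CCCCCC(=O)C(C)C(=O)C(C)C(=O)[C@@H](C)CO[Si](c1ccccc1)(c1ccccc1)C(C)(C)C
F7 | step 11 | 2-ethyl-6-(1-hydroxyethyl)-3,5-dimethyl-4H-pyran-4-one (racemic) | CCc1oc(C(C)O)c(C)c(=O)c1C
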